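**Retrosynthetic overview**
- The prenyl–quinone bond is cut last: Stille coupling of a quinone triflate with a prenylstannane.
- The triflate comes from the mono-methyl ether of 2,5-dihydroxy-3,6-di(indol-3-yl)-1,4-benzoquinone (didemethylasterriquinone D).
- Key disconnection: both indole C3–quinone bonds at once. The two enol carbons of 2,5-dihydroxy-1,4-benzoquinone, normally nucleophilic, are turned into electrophiles as a bis(phenyliodonium) ylide (a double enolonium equivalent), and each is attacked by one molecule of indole.
- Ring order: no ring is built. The quinone ring and both indole bicycles are bought intact, the two indoles are attached in one operation, then one OH becomes OMe and the other becomes OTf and then prenyl.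

Assumption: the target has no stereocentre and no stereogenic double bond, so the achiral compound itself is the required single species and no stereocontrol is needed.

**Step 1**
Reactants: 1 2,5-dihydroxy-1,4-benzoquinone; 2 (diacetoxyiodo)benzene; 3 indole
Product: 5 2,5-dihydroxy-3,6-di(1H-indol-3-yl)-1,4-benzoquinone, via bis(phenyliodonium) ylide 4 (not isolated)
Conditions: 2 (2.05 equiv), MeCN, rt, 3 h, dark; then 3 (3.0 equiv, two of which are incorporated), BF3·OEt2 (0.5 equiv), 0 °C to rt, 12 h
Reagents that add atoms: indole (the second equivalent of 3), c1ccc2[nH]ccc2c1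
Why: Proposed new method: two equivalents of PhI(OAc)2 convert both nucleophilic enol carbons of 1 into phenyliodonium ylide carbons (ylide formation from hydroxyquinones is a known reaction type), BF3 or the AcOH formed ties up the oxido oxygen to give an alkenyl(phenyl)iodonium (an enolonium equivalent), and one indole C3 attacks each of the two iodonium-bearing carbons by conjugate addition–elimination with loss of PhI, so two molecules of indole end up in 5; the closest known reaction type is the acid- or metal-promoted C-arylation of electron-rich arenes and indoles by phenyliodonium ylides of 2-hydroxy-1,4-naphthoquinone and cyclic 1,3-diketones, and the temperature is kept at or below rt to suppress the thermal carbene/Wolff ring contraction and 1,4-phenyl shift of such ylides; no stereocentre is formed.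

**Step 2**
Reactants: 5 2,5-dihydroxy-3,6-di(1H-indol-3-yl)-1,4-benzoquinone
Product: 6 2-hydroxy-5-methoxy-3,6-di(1H-indol-3-yl)-1,4-benzoquinone
Conditions: TMSCHN2 (1.0 equiv, slow addition), THF/MeOH 4:1, 0 °C, 1 h; chromatography, recovered 5 and di-ether recycled
Reagents that add atoms: (trimethylsilyl)diazomethane, C[Si](C)(C)C=[N+]=[N-]
Why: Diazoalkane O-methylation of a vinylogous acid: the hydroxyquinone OH (pKa about 3–5) protonates the diazo reagent and is methylated while indole N–H is inert, and one equivalent on the symmetric diol gives the mono-ether as the main (statistical) product; no stereocentre is formed.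

**Step 3**
Reactants: 6 2-hydroxy-5-methoxy-3,6-di(1H-indol-3-yl)-1,4-benzoquinone
Product: 7 5-methoxy-3,6-di(1H-indol-3-yl)-1,4-benzoquinon-2-yl trifluoromethanesulfonate
Conditions: Tf2O (1.1 equiv), 2,6-lutidine (1.5 equiv), CH2Cl2, −78 to −20 °C, 1 h; short silica plug, used at once
Reagents that add atoms: trifluoromethanesulfonic anhydride, O=S(=O)(OS(=O)(=O)C(F)(F)F)C(F)(F)F
Why: O-sulfonylation of the hydroxyquinone anion gives the vinylogous acyl triflate; lutidine deprotonates only the acidic quinone OH and not the indole N–H, so triflation is chemoselective; no stereocentre is formed.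

**Step 4**
Reactants: 7 5-methoxy-3,6-di(1H-indol-3-yl)-1,4-benzoquinon-2-yl trifluoromethanesulfonate; 8 tributyl(3-methylbut-2-en-1-yl)stannane
Product: 9 2-methoxy-3,6-di(1H-indol-3-yl)-5-(3-methylbut-2-en-1-yl)-1,4-benzoquinone
Conditions: 8 (1.3 equiv), Pd2(dba)3 (2.5 mol%), P(2-furyl)3 (10 mol%), LiCl (3 equiv), NMP, 40 °C, 6 h
Reagents that add atoms: none
Why: Stille cross-coupling: zerovalent palladium inserts into the quinone C–OTf bond (a known reaction type for hydroxyquinone triflates), the prenyl group transmetalates from tin and couples through its unsubstituted CH2 terminus to give the linear prenyl side chain; no stereocentre is formed.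

**Compound list**
1 | 2,5-dihydroxy-1,4-benzoquinone | O=C1C=C(O)C(=O)C=C1O | starting material
2 | (diacetoxyiodo)benzene | CC(=O)OI(OC(C)=O)c1ccccc1 | starting material
3 | indole | c1ccc2[nH]ccc2c1 | starting material
4 | 2,5-dioxido-3,6-bis(phenyliodonio)-1,4-benzoquinone (bis-ylide) | [O-]C1=C([I+]c2ccccc2)C(=O)C([O-])=C([I+]c2ccccc2)C1=O | intermediate
5 | 2,5-dihydroxy-3,6-di(1H-indol-3-yl)-1,4-benzoquinone | OC1=C(c2c[nH]c3ccccc23)C(=O)C(O)=C(c2c[nH]c3ccccc23)C1=O | intermediate
6 | 2-hydroxy-5-methoxy-3,6-di(1H-indol-3-yl)-1,4-benzoquinone | COC1=C(c2c[nH]c3ccccc23)C(=O)C(O)=C(c2c[nH]c3ccccc23)C1=O | intermediate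
7 | 5-methoxy-3,6-di(1H-indol-3-yl)-1,4-benzoquinon-2-yl trifluoromethanesulfonate | COC1=C(c2c[nH]c3ccccc23)C(=O)C(OS(=O)(=O)C(F)(F)F)=C(c2c[nH]c3ccccc23)C1=O | intermediate
8 | tributyl(3-methylbut-2-en-1-yl)stannane | CCCC[Sn](CCCC)(CCCC)CC=C(C)C | starting material
9 | 2-methoxy-3,6-di(1H-indol-3-yl)-5-(3-methylbut-2-en-1-yl)-1,4-benzoquinone | COC1=C(c2c[nH]c3ccccc23)C(=O)C(CC=C(C)C)=C(c2c[nH]c3ccccc23)C1=O | target

**Totals**
Total step count: 4. Longest linear sequence: 4 steps (1 → 5 → 6 → 7 → 9).

**Steps most likely to fail**

Step 1 is the riskiest. The insoluble bis-ylide may react only once, may ring-contract through a carbene/ketene pathway, or the acid may oligomerise indole. The fallback keeps the iodonium umpolung but replaces the acid-promoted attack of free indole by a palladium cross-coupling. It sets out from 4, now filtered off and washed after the first half of step 1. The bis-ylide 4 is coupled with two equivalents of commercial 1-Boc-indol-3-ylboronic acid pinacol ester using Pd(PPh3)4 and K3PO4 in aqueous dioxane at rt to 40 °C; zerovalent palladium inserts into each C–I bond with loss of iodobenzene. This gives 2,5-dihydroxy-3,6-bis(1-Boc-indol-3-yl)-1,4-benzoquinone F1. Removal of both Boc groups with TFA in CH2Cl2 comes back to the route at 5.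

Step 2 is next. The mono-methylation of a symmetric diacid is statistical, and a poor mono/di ratio would cost material. The fallback sets out from 5 and changes the logic from mono-alkylation to full alkylation followed by charge-controlled mono-dealkylation. Excess TMSCHN2 gives 2,5-dimethoxy-3,6-di(1H-indol-3-yl)-1,4-benzoquinone F2. One equivalent of NaOH in aqueous dioxane then displaces a single methoxide by addition–elimination. The resulting quinone-olate anion is too electron-rich to react again, so acidification comes back to the route at 6.

Step 4 is third. The triflate is flanked by an indolyl group and a carbonyl, the prenylstannane can couple at either allyl terminus to give some reverse-prenyl isomer, and the quinone can oxidise zerovalent palladium. The fallback sets out from 7 and builds the prenyl group in two stages. Stille coupling of 7 with allyltributylstannane (same Pd2(dba)3/P(2-furyl)3/LiCl system) has no regiochemical ambiguity and gives 2-allyl-5-methoxy-3,6-di(1H-indol-3-yl)-1,4-benzoquinone F3. Cross-metathesis of F3 with excess 2-methyl-2-butene, using second-generation Grubbs catalyst (H2IMes)(PCy3)Cl2Ru=CHPh in CH2Cl2 at 40 °C, then installs the trisubstituted alkene and comes back to the route at 9.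

**Further compounds**
F1 | step 1 | 2,5-dihydroxy-3,6-bis[1-(tert-butoxycarbonyl)indol-3-yl]-1,4-benzoquinone | OC1=C(c2cn(C(=O)OC(C)(C)C)c3ccccc23)C(=O)C(O)=C(c2cn(C(=O)OC(C)(C)C)c3ccccc23)C1=O
F2 | step 2 | 2,5-dimethoxy-3,6-di(1H-indol-3-yl)-1,4-benzoquinone | COC1=C(c2c[nH]c3ccccc23)C(=O)C(OC)=C(c2c[nH]c3ccccc23)C1=O
F3 | step 4 | 2-allyl-5-methoxy-3,6-di(1H-indol-3-yl)-1,4-benzoquinone | COC1=C(c2c[nH]c3ccccc23)C(=O)C(CC=C)=C(c2c[nH]c3ccccc23)C1=O
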